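Atom labels follow ent-kaurane numbering: ring A = C1–C5, C10; γ-lactone C4–C19H2–O–C6(=O)–C5; δ-lactone C10–C20H2–O–C7(=O)–C8–C9; ring C = C8, C9, C11, C12, C13, C14; ring D = C8, C14, C13, C16, C15. Compound numbers are those of the steps and the compound list.

## Analysis of the target

Guidongnin C (35) is a 6,7-seco-ent-kaurane: ring A carries a cis-fused γ-lactone and is joined through the spiro carbon C10 to a δ-lactone, which shares C8–C9 with the bicyclo[3.2.1]octane formed by rings C and D. There are eight stereocentres (C4, C5, C8, C9, C10, C11, C13, C16), of which C4, C8 and C10 are quaternary. On ring A, C19, C6 and C20 lie on one face and the C18 methyl and C9 on the other; on the δ-lactone, C14 and C11 are cis to C1 and C15 is cis to C5. C13 follows from C8 through the bridge, the C11 hydroxyl is equatorial on ring C, and the C16 methyl points toward ring C (endo). Sensitive points are the non-enolisable β-keto lactone at C8 (open to retro-Claisen cleavage by nucleophilic base), the C16 centre α to C15, and the two oxygens O19 and O20, both within reach of C6, so that a free C20 alkoxide beside the γ-lactone can start acyl migration. The hard part is C8: it is quaternary, bears the carbonyl carbons C7 and C15 and is bonded to C9, which sits next to the spiro centre C10, so intermolecular bond formation at C8 is unattractive. The strategy rests on the array C14–C8(–C15)–C9–C11: if C8=C9 is an alkene conjugated to a C11 ketone and C15 is the carbinol carbon of a cyclobutanol that still holds C14, a 1,2-shift of C14 from C15 to C8 creates the quaternary centre, the C15 ketone and the five-membered ring in one unimolecular, strain-releasing event.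

## Retrosynthetic reasoning

**C16–H (35 from 34).** The C16 methyl is traced to the exocyclic alkene C16=C17 of 34. This is cut last because addition of hydrogen from the open exo face of ring D gives the endo methyl, a centre that should not be exposed to base afterwards.

**C16–C17 and C11–O (34 from 31 from 30).** The C16–C17 bond is cut back to the C15 silyl enol ether 31, a regiodefined nucleophile for a one-carbon Mannich electrophile. The C11 carbinol is cut back to the ketone of 30. In 30 the C15 carbonyl is masked as the enol ether, so hydride can reach only C11; without this, the two ring ketones could not be told apart.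

**C12–C13, ring C (30 from 28 from 27).** The bond is cut as an intramolecular Michael addition of the methyl ketone carbon C12 to C13 of a cyclopentenone, with the resulting C15 enolate trapped on oxygen. The enone 28 comes from 27 by dehydrogenation; C16–C13 is the only place where a ketone of 27 can be desaturated, because C8 and C10 carry no hydrogen.

**C8–C14, key disconnection (27 from 26).** C14 is returned from C8 to C15, which turns the cyclopentanone into a cyclobutanol and C8–C9 into an alkene conjugated with the C11 ketone. The forward shift must place C14 on the face of C8 that is cis to C1. What is gained is that the C8 centre is made without any external reagent approaching it.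

**C9–C11 (26 from 24 from 23).** The acetyl group is cut from C9 as a cross-coupling of enol triflate 24 with a masked acetyl nucleophile. The C8=C9 alkene is not made by condensing an ester α-carbon with a C9/C11 1,2-diketone: the methyl hydrogens of such a diketone are far more acidic than those of the ester, and a free β-hydroxy ester would fragment. The alkene is instead taken from the β-keto lactone 23, where its position is fixed by the ring.

**C8–C9 and C20–O (23 from 22 from 21 from 19 and 6).** C8–C9 is cut as an intramolecular aldol addition of the ester α-carbon to a non-enolisable C9 aldehyde, followed by oxidation. The C20–O–C7 bond is an ester linkage between alcohol 19 and acid 6. Acid 6 carries C7, C8 and the whole cyclobutanol and comes from 1 and 2 through 4 and 5.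

**C10–C9 (19 from 18 from 17 from 16).** C10 is made quaternary by C-alkylation of enol ether 17 with a formate-level one-carbon electrophile. The aldehyde carbon of 16 acidifies C10–H and becomes C20 after reduction; the incoming carbon becomes C9. The forward step must bring C9 in on the face away from the lactone.

**Ring A (16 from 14 from 13 from 11 from 9 and 10).** The C20 aldehyde is unmasked from a dioxolane and the γ-lactone comes from the anhydride of 11. C3–C4 and C5–C10 are cut as a Diels–Alder reaction of diene 9 with 10. This sets the cis relationship of C19 and C6 and the quaternary C4 in one step, and C4 is the only centre whose absolute configuration has to be fixed there. Diene 9 comes from 7 by two olefinations through 8.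

## Alternatives that were turned down

**Alternative 1:** The C4–C5 bond of ring A is disconnected in a [3,3] sense, with C2 re-attached to the oxygen of the C6 carboxyl. The forward key step is a ring-contracting ester-enolate Claisen rearrangement that delivers the ring A cyclohexene acid A1.
- For it: C4 and C5 are set relative to a pre-existing C10 in one suprafacial event, and the propynyl group for C9, C11 and C12 is already in place. On control of the ring A triad it is stronger than the chosen route, which separates facial diastereomers after a Diels–Alder reaction.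
- Against it: the strategic step is spent on ring A, which a cycloaddition builds in one step, and C8 and rings C and D remain unsolved. The lactone needs an enantiopure quaternary C10 and a geometrically pure trisubstituted alkene beforehand, chair and boat transition states compete in ring contractions, and the C2=C3 alkene of A1 must later be saturated beside an alkyne.
- Comparison: the chosen strategy offers in its place a solution for the most congested carbon, C8.

**Alternative 2:** The C13–C16 bond of ring D is disconnected. The forward key step is an anodic coupling in which the radical cation of a C15=C16 silyl enol ether is captured by a ring C allylsilane, giving the bicyclic keto ester A2.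
- For it: the bicyclo[3.2.1]octane and the C16 methyl are made in one reagent-free step on a small fragment, and C8 is quaternary from a simple β-keto ester alkylation. For ring D and C16 it is shorter than the five-step endgame used here.
- Against it: in A2, C9 is a methylene carbon that must later be bonded to the quaternary spiro carbon C10, the most hindered intermolecular union in the molecule. The C11 oxygen must be placed regioselectively on the C11=C12 alkene, the epimerisable endo methyl must survive many steps, and two enantiopure halves have to be matched.
- Comparison: the chosen strategy has C9–C10 from the start and forms C8 intramolecularly.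

**Alternative 3:** C8–C9 and C13–C14 are disconnected together. The forward key step is an ester-tethered Diels–Alder reaction of an acylacrylate methylene (C8=C14) on O20 with a butadienyl group on C10, giving the tricyclic bis-lactone A3.
- For it: the δ-lactone, ring C, C8 and C9 arise in one step after a simple acylation, and the propanoyl group brings C15–C17. In step count to C8 it is stronger than the chosen route.
- Against it: α-acyl acrylates dimerise and polymerise, the ester tether disfavours the reactive conformer and calls for high temperature, and facial and endo/exo selectivity together decide C8 and C9 among four outcomes. In A3, C13 is an unactivated allylic methylene, so ring D closure needs further oxidation, and C11 must be hydrated regioselectively.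
- Comparison: the chosen strategy offers a low-temperature unimolecular step with one new quaternary centre, a correctable C9, and an enone that directly enables ring C closure.

Key step: step 19

Assumption (chemistry): in step 6 the two π-facial diastereomers can be separated and the one drawn as 11 is carried on; its dioxolane stereocentre is removed in step 9.

## Steps

Step 1
Reactants: 1 cyclobutanone; 2 ethyl bromoacetate
Product: 4 ethyl 2-(1-hydroxycyclobutyl)acetate, via zinc ester enolate 3 (not isolated)
Conditions: Zn dust (TMSCl-activated), THF, 50 °C; then 1 M HCl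
Reagents that add atoms: none
Why: Reformatsky reaction; the zinc enolate adds to the strained, electrophilic ketone without ester self-condensation, and no stereocentre is formed.

Step 2
Reactants: 4 ethyl 2-(1-hydroxycyclobutyl)acetate
Product: 5 ethyl 2-[1-(triethylsilyloxy)cyclobutyl]acetate
Conditions: TESOTf, 2,6-lutidine, CH2Cl2, −78 → 0 °C
Reagents that add atoms: triethylsilyl trifluoromethanesulfonate, CC[Si](CC)(CC)OS(=O)(=O)C(F)(F)F
Why: Silyl triflate with a hindered pyridine silylates the tertiary alcohol; the ether prevents retro-aldol loss of 1 at the later enolate and β-keto lactone stages.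

Step 3
Reactants: 5 ethyl 2-[1-(triethylsilyloxy)cyclobutyl]acetate
Product: 6 2-[1-(triethylsilyloxy)cyclobutyl]acetic acid
Conditions: LiOH·H2O, THF/MeOH/H2O, 23 °C; then 1 M HCl to pH 4, 0 °C
Reagents that add atoms: lithium hydroxide, [Li+].[OH-]
Why: Ester saponification; the tertiary silyl ether should tolerate hydroxide and a brief, cold acidification.

Step 4
Reactants: 7 (R)-2,2-dimethyl-1,3-dioxolane-4-carbaldehyde
Product: 8 (S,E)-3-(2,2-dimethyl-1,3-dioxolan-4-yl)prop-2-enal
Conditions: Ph3P=CHCHO, toluene, 23 → 60 °C
Reagents that add atoms: (triphenylphosphoranylidene)acetaldehyde, O=CC=P(c1ccccc1)(c1ccccc1)c1ccccc1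
Why: Wittig olefination with a stabilised ylide gives the (E)-enal; the dioxolane stereocentre is retained (its descriptor changes only through ligand priorities).

Step 5
Reactants: 8 (S,E)-3-(2,2-dimethyl-1,3-dioxolan-4-yl)prop-2-enal
Product: 9 (S,E)-4-(buta-1,3-dien-1-yl)-2,2-dimethyl-1,3-dioxolane
Conditions: Ph3PCH3Br, KN(SiMe3)2, THF, −78 → 0 °C
Reagents that add atoms: methyltriphenylphosphonium bromide, C[P+](c1ccccc1)(c1ccccc1)c1ccccc1.[Br-]
Why: Wittig methylenation of the enal gives the (E)-1-substituted diene without touching the acetonide.

Step 6
Reactants: 9 (S,E)-4-(buta-1,3-dien-1-yl)-2,2-dimethyl-1,3-dioxolane; 10 citraconic anhydride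
Product: 11 (3aR,7S,7aS)-7-[(4S)-2,2-dimethyl-1,3-dioxolan-4-yl]-3a-methyl-3a,4,7,7a-tetrahydroisobenzofuran-1,3-dione
Conditions: toluene, BHT (cat.), 110 °C, sealed tube; 11 isolated by chromatography and crystallisation
Reagents that add atoms: none
Why: Thermal Diels–Alder reaction; the substituted diene terminus should bond to the unsubstituted carbon C5 of 10 (steric and frontier-orbital preference), and suprafacial endo addition gives the cis anhydride with the C10 substituent cis to C6. The absolute configuration of C4 is secured by separating the facial diastereomers; C10 is re-set in step 11.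

Step 7
Reactants: 11 Diels–Alder anhydride
Product: 13 (3aR,7S,7aS)-7-[(4S)-2,2-dimethyl-1,3-dioxolan-4-yl]-3a-methyl-3a,4,7,7a-tetrahydroisobenzofuran-1(3H)-one, via hydroxy acid 12 (not isolated)
Conditions: NaBH4, THF, 0 → 23 °C; then 1 M HCl to pH 3, 0 °C
Reagents that add atoms: none
Why: Borohydride reduction of a 2,2-disubstituted succinic anhydride takes place at the carbonyl next to the quaternary carbon (C19); the γ-hydroxy acid lactonises on acidification to the 19,6-olide.

Step 8
Reactants: 13 unsaturated γ-lactone
Product: 14 (3aR,7S,7aS)-7-[(4S)-2,2-dimethyl-1,3-dioxolan-4-yl]-3a-methylhexahydroisobenzofuran-1(3H)-one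
Conditions: H2 (1 atm), Pd/C, EtOAc, 23 °C
Reagents that add atoms: none
Why: Heterogeneous hydrogenation of the only alkene; removing C1=C2 prevents vinylogous attack at C2 in step 11.

Step 9
Reactants: 14 saturated γ-lactone acetonide
Product: 16 (3aR,7S,7aS)-3a-methyl-1-oxooctahydroisobenzofuran-7-carbaldehyde, via diol 15 (not isolated)
Conditions: H5IO6, EtOAc, 23 °C
Reagents that add atoms: none
Why: Periodic acid hydrolyses the terminal acetonide and cleaves the glycol in one operation; the auxiliary carbon is excised and C20 appears as the aldehyde without a free C20 alcohol next to the lactone.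

Step 10
Reactants: 16 ring A lactone aldehyde
Product: 17 tert-butyldimethylsilyl enol ether of 16 (C10=C20H–OSi, E/Z mixture; C4 and C5 as in 16)
Conditions: TBSOTf, Et3N, CH2Cl2, 0 → 23 °C
Reagents that add atoms: tert-butyldimethylsilyl trifluoromethanesulfonate, CC(C)(C)[Si](C)(C)OS(=O)(=O)C(F)(F)F
Why: Soft enolisation of the α-branched aldehyde; the lactone α-hydrogen at C5 is much less acidic and stays untouched, and C10 becomes planar.

Step 11
Reactants: 17 silyl enol ether
Product: 18 lactone aldehyde with quaternary C10 carrying CHO (C20, cis to C6) and CH(OMe)2 (C9, trans to C6)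
Conditions: HC(OMe)3, TMSOTf (10 mol %), CH2Cl2, −78 → −40 °C
Reagents that add atoms: trimethyl orthoformate, COC(OC)OC
Why: Mukaiyama-type alkylation of the enol ether by the dimethoxycarbenium ion. The electrophile should enter equatorially, away from the axial C19 and the lactone, so the new carbon (C9) is trans and the original formyl carbon (C20) cis to C6, the C10 configuration of 35.

Step 12
Reactants: 18 acetal aldehyde
Product: 19 C20 primary alcohol of 18 (C9 dimethyl acetal retained)
Conditions: NaBH4, EtOH/THF, −20 °C; AcOH quench
Reagents that add atoms: none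
Why: Chemoselective reduction of the neopentyl aldehyde beside acetal and lactone; low temperature and an acidic quench keep the C20 alkoxide from attacking C6 (acyl migration to O20).

Step 13
Reactants: 19 C20 alcohol; 6 2-[1-(triethylsilyloxy)cyclobutyl]acetic acid
Product: 20 C20 ester of 19 with acid 6
Conditions: EDC·HCl, DMAP (cat.), CH2Cl2, 0 → 23 °C
Reagents that add atoms: none
Why: Carbodiimide (Steglich) esterification of the primary alcohol under near-neutral conditions.

Step 14
Reactants: 20 acetal ester
Product: 21 C9 aldehyde of 20 (acetal removed; silyl ether and both esters retained)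
Conditions: TESOTf, 2,4,6-collidine, CH2Cl2, 0 °C; then H2O
Reagents that add atoms: water, O
Why: Silyl triflate and collidine convert an aldehyde-derived dimethyl acetal into a pyridinium intermediate that water hydrolyses; this known mild acetal cleavage leaves silyl ethers and esters intact.

Step 15
Reactants: 21 aldehyde ester
Product: 22 spiro β-hydroxy δ-lactone (C9–OH, C8–H; epimer mixture at C8 and C9)
Conditions: LiN(SiMe3)2, THF, −78 °C; NH4Cl
Reagents that add atoms: none
Why: Intramolecular aldol addition; the ester α-CH2 (C8) is the only readily enolised position and adds to the non-enolisable C9 aldehyde in a six-membered closure (6-enolendo-exo-trig). The new centres are removed in steps 16 and 17.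

Step 16
Reactants: 22 β-hydroxy δ-lactone
Product: 23 spiro β-keto δ-lactone (C9 ketone)
Conditions: Dess–Martin periodinane, NaHCO3, CH2Cl2, 23 °C
Reagents that add atoms: none
Why: Buffered Dess–Martin oxidation of the secondary alcohol; the silyl ether keeps the β-silyloxy β-keto lactone from retro-aldol cleavage.

Step 17
Reactants: 23 β-keto δ-lactone
Product: 24 C9 enol triflate (C8=C9 in the δ-lactone ring)
Conditions: KN(SiMe3)2, PhNTf2, THF, −78 → 0 °C
Reagents that add atoms: N-phenylbis(trifluoromethanesulfonimide), O=S(=O)(N(c1ccccc1)S(=O)(=O)C(F)(F)F)C(F)(F)F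
Why: O-sulfonylation of the cyclic β-keto ester enolate gives the conjugated enol triflate and fixes the alkene position and geometry through the ring.

Step 18
Reactants: 24 enol triflate
Product: 26 4-acetyl-3-(1-hydroxycyclobutyl) unsaturated spiro δ-lactone, via ethoxyvinyl diene 25 (not isolated)
Conditions: tributyl(1-ethoxyvinyl)stannane, Pd(PPh3)4 (10 mol %), CuI (20 mol %), LiCl, DMF, 60 °C; then 1 M HCl, THF, 23 °C
Reagents that add atoms: tributyl(1-ethoxyvinyl)stannane, CCCC[Sn](CCCC)(CCCC)C(=C)OCC; water, O
Why: Stille coupling of the enol triflate (zerovalent palladium, with CuI and LiCl for a hindered triflate), then aqueous acid hydrolyses the enol ether to the acetyl group and removes the triethylsilyl group. 26 may rest as its ring-closed hemiketal (O15 on C11), which reopens under the conditions of step 19.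

Step 19
Reactants: 26 acetyl hydroxycyclobutyl lactone
Product: 27 spiro cyclopentanone keto bis-lactone (C8 and C9 set; C14 and the C9 acetyl cis to C1)
Conditions: TsOH·H2O (20 mol %), toluene, 60 °C
Reagents that add atoms: none
Why: Protonation (or hydrogen bonding) of the C11 carbonyl of the (E)-4-oxo-2-enoate unit makes C8, β to the ketone, the electrophilic carbon; the C15–C14 bond, held perpendicular to the alkene plane, shifts to C8 while the hydroxyl oxygen turns C15 into the ketone, and the resulting C9=C11 enol tautomerises. The closest known reaction type is the vinylogous α-ketol (semipinacol) rearrangement of 1-(β-acylvinyl)cyclobutanols under acid or amine catalysis. The cyclopentanone that becomes ring D forms by one-carbon ring expansion, a suprafacial 1,2-alkyl shift with retention at C14, not by an end-to-end cyclisation, so no Baldwin mode applies and C8 becomes the spiro centre. The new C8 centre is controlled by C10: in the half-chair of the unsaturated δ-lactone the bulkier C5 arm with its γ-lactone should stand pseudoaxial to avoid allylic strain with the C9 acetyl, so it covers one face and C14 arrives on the face cis to C1. C9 is set on protonation of the enol and can equilibrate through that enol; the acetyl group should prefer the less crowded face shared with C1 and C14, which is the epimer needed for ring C. The step needs site selectivity for C8 over C9, secured because the ketone outweighs the lactone carbonyl in polarising the alkene, and it needs the shift to outrun loss of cyclobutanone and aldol closure of the 1,4-diketone, which acid rather than base and a moderate temperature favour. Both cyclobutane methylenes are equivalent, so there is no choice of migrating group, and release of four-ring strain makes the shift irreversible.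

Step 20
Reactants: 27 spiro cyclopentanone
Product: 28 spiro cyclopentenone (C15 ketone, C16=C13)
Conditions: IBX, 4-methoxypyridine N-oxide, DMSO, 23 °C
Reagents that add atoms: none
Why: IBX dehydrogenation through the C15 enol; C16–C13 is the only site in 27 where a ketone can be desaturated, since C8 and C10 are quaternary and the acetyl group has no β-hydrogen.

Step 21
Reactants: 28 cyclopentenone methyl ketone
Product: 30 tetracyclic C11 ketone with C15 tert-butyldimethylsilyl enol ether (rings C and D closed), via lithium enolate 29 (not isolated)
Conditions: LiN(SiMe3)2, THF, −78 → −20 °C; then TBSOTf, −78 °C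
Reagents that add atoms: tert-butyldimethylsilyl trifluoromethanesulfonate, CC(C)(C)[Si](C)(C)OS(=O)(=O)C(F)(F)F
Why: Kinetic deprotonation of the methyl ketone and intramolecular Michael addition (6-enolendo-exo-trig) close ring C and fix C13 through the bridge. O-silylation of the resulting C15 enolate keeps the two carbonyls distinguishable; aldol attack on C15 would be a disfavoured 5-enolendo closure.

Step 22
Reactants: 30 C11 ketone silyl enol ether
Product: 31 C11 equatorial alcohol (C15 silyl enol ether retained)
Conditions: NaBH4, EtOH/THF, −20 °C; AcOH quench
Reagents that add atoms: none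
Why: With C15 masked, hydride meets only the C11 ketone. The face of C11 toward C10 is blocked by the axial spiro centre, so hydride should arrive from the side of the C15–C16 bridge and give the equatorial alcohol, which is also the more stable one.

Step 23
Reactants: 31 hydroxy silyl enol ether
Product: 34 11-hydroxy-16-methylene-15-ketone (exocyclic enone), via Mannich base 32 (not isolated), via ammonium iodide 33 (not isolated)
Conditions: CH2=NMe2+ I− (Eschenmoser's salt), CH2Cl2, 23 °C; then MeI; then DBU, 23 °C
Reagents that add atoms: N,N-dimethylmethyleneiminium iodide, C=[N+](C)C.[I-]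
Why: Mannich reaction of the silyl enol ether puts C17 on C16 regiospecifically; N-methylation and base-induced elimination give the α-methylene ketone.

Step 24
Reactants: 34 exocyclic enone
Product: 35 guidongnin C
Conditions: H2 (1 atm), Pd/C, EtOAc, 23 °C
Reagents that add atoms: none
Why: Hydrogen should add to the exocyclic alkene from the exo face of ring D, away from ring C, which places the methyl endo as in 35; no base follows, so C16 is not epimerised.

## Compound list

1 | cyclobutanone | O=C1CCC1 | starting material
2 | ethyl bromoacetate | CCOC(=O)CBr | starting material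
3 | ethyl (bromozincio)acetate (Reformatsky reagent) | CCOC(=O)C[Zn]Br | intermediate
4 | ethyl 2-(1-hydroxycyclobutyl)acetate | CCOC(=O)CC1(O)CCC1 | intermediate
5 | ethyl 2-[1-(triethylsilyloxy)cyclobutyl]acetate | CCOC(=O)CC1(O[Si](CC)(CC)CC)CCC1 | intermediate
6 | 2-[1-(triethylsilyloxy)cyclobutyl]acetic acid | OC(=O)CC1(O[Si](CC)(CC)CC)CCC1 | intermediate
7 | (R)-2,2-dimethyl-1,3-dioxolane-4-carbaldehyde | O=C[C@H]1COC(C)(C)O1 | starting material
8 | (S,E)-3-(2,2-dimethyl-1,3-dioxolan-4-yl)prop-2-enal | O=C/C=C/[C@H]1COC(C)(C)O1 | intermediate
9 | (S,E)-4-(buta-1,3-dien-1-yl)-2,2-dimethyl-1,3-dioxolane | C=C/C=C/[C@H]1COC(C)(C)O1 | intermediate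
10 | citraconic anhydride (3-methylfuran-2,5-dione) | CC1=CC(=O)OC1=O | starting material
11 | (3aR,7S,7aS)-7-[(4S)-2,2-dimethyl-1,3-dioxolan-4-yl]-3a-methyl-3a,4,7,7a-tetrahydroisobenzofuran-1,3-dione | CC1(C)OC[C@@H](O1)[C@H]1C=CC[C@@]2(C)C(=O)OC(=O)[C@H]21 | intermediate
12 | ring-opened hydroxy acid of 11 (C19 CH2OH and C6 CO2H cis on ring A) | CC1(C)OC[C@@H](O1)[C@H]1C=CC[C@@](C)(CO)[C@H]1C(O)=O | intermediate
13 | (3aR,7S,7aS)-7-[(4S)-2,2-dimethyl-1,3-dioxolan-4-yl]-3a-methyl-3a,4,7,7a-tetrahydroisobenzofuran-1(3H)-one | CC1(C)OC[C@@H](O1)[C@H]1C=CC[C@@]2(C)COC(=O)[C@H]21 | intermediate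
14 | (3aR,7S,7aS)-7-[(4S)-2,2-dimethyl-1,3-dioxolan-4-yl]-3a-methylhexahydroisobenzofuran-1(3H)-one | CC1(C)OC[C@@H](O1)[C@H]1CCC[C@@]2(C)COC(=O)[C@H]21 | intermediate
15 | (3aR,7S,7aS)-7-[(1S)-1,2-dihydroxyethyl]-3a-methylhexahydroisobenzofuran-1(3H)-one | OC[C@@H](O)[C@H]1CCC[C@@]2(C)COC(=O)[C@H]21 | intermediate
16 | (3aR,7S,7aS)-3a-methyl-1-oxooctahydroisobenzofuran-7-carbaldehyde | O=C[C@H]1CCC[C@@]2(C)COC(=O)[C@H]21 | intermediate
17 | tert-butyldimethylsilyl enol ether of 16 (C10=C20H–OSi; C4, C5 as in 16) | CC(C)(C)[Si](C)(C)OC=C1CCC[C@@]2(C)COC(=O)[C@H]21 | intermediate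
18 | ring A lactone with quaternary C10: CHO (C20) cis and CH(OMe)2 (C9) trans to C6 | COC(OC)[C@@]1(CCC[C@@]2(C)COC(=O)[C@H]21)C=O | intermediate
19 | C20 primary alcohol of 18 | COC(OC)[C@@]1(CCC[C@@]2(C)COC(=O)[C@H]21)CO | intermediate
20 | C20 ester of 19 with acid 6 | COC(OC)[C@@]1(CCC[C@@]2(C)COC(=O)[C@H]21)COC(=O)CC1(O[Si](CC)(CC)CC)CCC1 | intermediate
21 | C9 aldehyde of 20 | O=C[C@@]1(CCC[C@@]2(C)COC(=O)[C@H]21)COC(=O)CC1(O[Si](CC)(CC)CC)CCC1 | intermediate
22 | spiro β-hydroxy δ-lactone (C9–OH; C8 bears the silyloxycyclobutyl group; epimers at C8, C9) | OC1C(C2(O[Si](CC)(CC)CC)CCC2)C(=O)OC[C@]13CCC[C@@]2(C)COC(=O)[C@H]23 | intermediate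
23 | spiro β-keto δ-lactone (C9 ketone) | O=C1C(C2(O[Si](CC)(CC)CC)CCC2)C(=O)OC[C@]13CCC[C@@]2(C)COC(=O)[C@H]23 | intermediate
24 | C9 enol triflate of 23 | FC(F)(F)S(=O)(=O)OC1=C(C2(O[Si](CC)(CC)CC)CCC2)C(=O)OC[C@]13CCC[C@@]2(C)COC(=O)[C@H]23 | intermediate
25 | C9 (1-ethoxyvinyl) diene | CCOC(=C)C1=C(C2(O[Si](CC)(CC)CC)CCC2)C(=O)OC[C@]13CCC[C@@]2(C)COC(=O)[C@H]23 | intermediate
26 | 4-acetyl-3-(1-hydroxycyclobutyl) unsaturated δ-lactone spiro-fused to the ring A γ-lactone (key-step precursor) | CC(=O)C1=C(C2(O)CCC2)C(=O)OC[C@]13CCC[C@@]2(C)COC(=O)[C@H]23 | intermediate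
27 | spiro cyclopentanone keto bis-lactone (key-step product) | CC(=O)[C@@H]1[C@]2(CCCC2=O)C(=O)OC[C@]13CCC[C@@]2(C)COC(=O)[C@H]23 | intermediate
28 | spiro cyclopentenone (C16=C13) of 27 | CC(=O)[C@@H]1[C@]2(CC=CC2=O)C(=O)OC[C@]13CCC[C@@]2(C)COC(=O)[C@H]23 | intermediate
29 | lithium C15 enolate of the tetracyclic C11 ketone | C1=C(O[Li])[C@]23C[C@H]1CC(=O)[C@H]2[C@@]1(CCC[C@@]2(C)COC(=O)[C@H]21)COC3=O | intermediate
30 | tetracyclic C11 ketone, C15 tert-butyldimethylsilyl enol ether | C1=C(O[Si](C)(C)C(C)(C)C)[C@]23C[C@H]1CC(=O)[C@H]2[C@@]1(CCC[C@@]2(C)COC(=O)[C@H]21)COC3=O | intermediate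
31 | C11 equatorial alcohol of 30 | C1=C(O[Si](C)(C)C(C)(C)C)[C@]23C[C@H]1C[C@@H](O)[C@H]2[C@@]1(CCC[C@@]2(C)COC(=O)[C@H]21)COC3=O | intermediate
32 | C16 (dimethylaminomethyl) C15 ketone (Mannich base; C16 epimers) | CN(C)CC1C(=O)[C@]23C[C@H]1C[C@@H](O)[C@H]2[C@@]1(CCC[C@@]2(C)COC(=O)[C@H]21)COC3=O | intermediate
33 | trimethylammonium iodide of 32 | C[N+](C)(C)CC1C(=O)[C@]23C[C@H]1C[C@@H](O)[C@H]2[C@@]1(CCC[C@@]2(C)COC(=O)[C@H]21)COC3=O.[I-] | intermediate
34 | 11-hydroxy-16-methylene-15-ketone | C=C1C(=O)[C@]23C[C@H]1C[C@@H](O)[C@H]2[C@@]1(CCC[C@@]2(C)COC(=O)[C@H]21)COC3=O | intermediate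
35 | guidongnin C | C[C@H]1C(=O)[C@]23C[C@H]1C[C@@H](O)[C@H]2[C@@]1(CCC[C@@]2(C)COC(=O)[C@H]21)COC3=O | target

## Step count and least certain steps

Total: 24 steps (steps 1–3 make acid 6; steps 4–24 are the main line). Longest linear sequence: 21 steps, from 7 to 35.

**Step 19 (key step).** The shift may occur on the wrong face of C8, because the bias from C10 is relayed over two bonds, or it may be outrun by loss of cyclobutanone or by aldol closure of the 1,4-diketone. Fallback, from 26: nucleophilic epoxidation of the electron-poor alkene (t-BuOOH, DBU) should give the epoxy lactone F1 with oxygen on the more accessible face. A Lewis acid (BF3·OEt2, CH2Cl2, −78 °C) should then open the epoxide at C8 with migration of C14 anti to the departing oxygen, an epoxy-alcohol semipinacol ring expansion that gives the C9-hydroxy spiro cyclopentanone F2. Because migration is anti to the reagent-installed oxygen, the facial outcome is opposite to that of the direct shift. Reductive removal of the C9 hydroxyl α to the C11 ketone (SmI2, MeOH, THF) returns to 27.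

**Step 6.** Poor π-facial selectivity, or diastereomers that do not separate, would leave the absolute configuration at C4 unsecured; regiochemical leakage is a lesser concern. Fallback, from 10: cycloaddition with the achiral diene (E)-5-(benzyloxy)penta-1,3-diene F3 gives the racemic anhydride F4. Borohydride reduction as in step 7 gives the benzyl ether lactone F5, which is resolved by preparative chromatography on a chiral stationary phase. Hydrogenation and hydrogenolysis (H2, Pd/C) give the hydroxy lactone F6, and Dess–Martin oxidation returns to 16.

**Step 11.** The electrophile may attack C10 from the lactone face, which would invert the spiro centre. Fallback, from 17: a Mukaiyama aldol reaction with aqueous formaldehyde (Sc(OTf)3 cat., THF/H2O) exploits that same facial preference in reverse roles. The hydroxymethyl group then arrives as C20 on the lactone face and the original formyl carbon becomes C9, giving the hydroxy aldehyde F7. Esterification of F7 with 6 (EDC·HCl, DMAP) returns to 21 and saves two steps.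

**Step 18.** Oxidative addition and transmetalation at a tetrasubstituted enol triflate flanked by two fully substituted carbons may be slow, so that loss of the triflate competes. Fallback, from 24: Sonogashira coupling with ethynyltrimethylsilane (PdCl2(PPh3)2, CuI, Et3N), whose linear partner is less sensitive to crowding, gives the silyl enyne F8. Acid-mediated Markovnikov hydration (HgSO4, aqueous H2SO4, THF) with loss of both silyl groups returns to 26.

**Step 21.** Deprotonation at a site other than the methyl group, or proton transfer between the C15 enolate and the new C11 ketone before silylation, would scramble the enol ether; 28 might also cyclise early in step 20, giving the unprotected diketone. Fallback, from 28: a Morita–Baylis–Hillman reaction with aqueous formaldehyde (imidazole, THF/H2O) puts C17 on C16 before ring closure and gives the hydroxymethyl enone F9. DBU then effects the Michael closure of ring C and dehydration to the 16-methylene diketone F10. Hydrogenation (H2, Pd/C) gives the 16-methyl diketone F11, in which C15 is flanked by the quaternary C8 and the substituted C16. Reduction under non-basic conditions (NaBH4, CeCl3·7H2O, MeOH, −78 °C) should then take the C11 ketone and returns to 35.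

## Further compounds

F1 | step 19 | C8,C9-epoxide of 26 (oxygen on the face cis to C5) | CC(=O)[C@]12O[C@@]1(C1(O)CCC1)C(=O)OC[C@]23CCC[C@@]1(C)COC(=O)[C@H]13
F2 | step 19 | C9-hydroxy spiro cyclopentanone keto bis-lactone | CC(=O)[C@]1(O)[C@]2(CCCC2=O)C(=O)OC[C@]13CCC[C@@]2(C)COC(=O)[C@H]23
F3 | step 6 | (E)-5-(benzyloxy)penta-1,3-diene | C=C/C=C/COCc1ccccc1
F4 | step 6 | racemic 7-(benzyloxymethyl)-3a-methyl-3a,4,7,7a-tetrahydroisobenzofuran-1,3-dione (all-cis; one enantiomer drawn) | c1ccccc1COC[C@H]1C=CC[C@@]2(C)C(=O)OC(=O)[C@H]21
F5 | step 6 | (3aR,7S,7aS)-7-(benzyloxymethyl)-3a-methyl-3a,4,7,7a-tetrahydroisobenzofuran-1(3H)-one (after resolution) | c1ccccc1COC[C@H]1C=CC[C@@]2(C)COC(=O)[C@H]21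
F6 | step 6 | (3aR,7S,7aS)-7-(hydroxymethyl)-3a-methylhexahydroisobenzofuran-1(3H)-one | OC[C@H]1CCC[C@@]2(C)COC(=O)[C@H]21
F7 | step 11 | ring A lactone with quaternary C10 carrying CHO (C9) and CH2OH (C20, cis to C6) | O=C[C@@]1(CCC[C@@]2(C)COC(=O)[C@H]21)CO
F8 | step 18 | C9 (trimethylsilylethynyl) enyne lactone | C[Si](C)(C)C#CC1=C(C2(O[Si](CC)(CC)CC)CCC2)C(=O)OC[C@]13CCC[C@@]2(C)COC(=O)[C@H]23
F9 | step 21 | 16-(hydroxymethyl) cyclopentenone of 28 | CC(=O)[C@@H]1[C@]2(CC=C(CO)C2=O)C(=O)OC[C@]13CCC[C@@]2(C)COC(=O)[C@H]23
F10 | step 21 | tetracyclic 16-methylene-11,15-diketone | C=C1C(=O)[C@]23C[C@H]1CC(=O)[C@H]2[C@@]1(CCC[C@@]2(C)COC(=O)[C@H]21)COC3=O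
F11 | step 21 | tetracyclic 16-methyl-11,15-diketone | C[C@H]1C(=O)[C@]23C[C@H]1CC(=O)[C@H]2[C@@]1(CCC[C@@]2(C)COC(=O)[C@H]21)COC3=O
A1 | alternative 1 | 6-[(4-methoxybenzyloxy)methyl]-2-[(tert-butyldimethylsilyloxy)methyl]-2-methyl-6-(prop-1-ynyl)cyclohex-3-ene-1-carboxylic acid | OC(=O)[C@@H]1[C@](C)(CO[Si](C)(C)C(C)(C)C)C=CC[C@@]1(COCc1ccc(OC)cc1)C#CC
A2 | alternative 2 | methyl 7-methyl-6-oxobicyclo[3.2.1]oct-2-ene-5-carboxylate | COC(=O)[C@@]12C[C@@H](C=CC1)[C@@H](C)C2=O
A3 | alternative 3 | tricyclic bis-lactone with ring C cyclohexene and a C8 propanoyl group | CCC(=O)[C@]12CCC=C[C@H]1[C@@]1(CCC[C@@]3(C)COC(=O)[C@@H]13)COC2=O
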